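**Plan**
- Retrosynthetic cuts, in order: the O–C6 bond of the 1,2-dioxane (ring A); the C3–O bond (hydroperoxide added to a C1–C3 enal); C4–C5 (alkenylzinc plus the ketone of methyl 4-oxopent-2-enoate); C5=C6/C6–C7 (carbocupration of propyne); C11–C12 and C12–CH3 (two couplings on a 1,1-dibromoalkene); C9–C10 (acetylide alkylation).
- Forward: the C7–C14 side chain is built first and joined to C1–C4; the γ-lactone (ring B) is formed next; ring A is closed last from a hydroperoxide on C3.
- Enabling feature: C6 is a fully substituted carbon joined through the C5 methylene to the quaternary lactone carbon C4. It is therefore the tertiary end of a trisubstituted C5=C6 alkene lying 1,3 to the peroxide-bearing C3 of ring B, so a C3–OOH group reaches it in a six-membered Markovnikov closure, and the Z geometry of that alkene encodes the C6 configuration.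
- Stereochemistry: C8 from (R)-3-bromo-2-methylpropan-1-ol; C4 by ligand-controlled alkenylzinc addition; C3 by iminium-catalysed peroxidation; C6 by anti peroxymercuration of the Z-alkene through the chair with the C4 methyl equatorial; alkene geometries by syn-carbometalations and stereoretentive couplings.

Key step: step 14

Remark: atom numbers follow the polyketide chain of the target (C1 lactone carbonyl, C3/C4 ring fusion, C6 peroxide carbon, C14 benzylic CH2); the facial sense of the two catalyst-controlled steps (7 and 11) is assigned from the accepted steric models, and the antipodal ligand or catalyst would be used if an early intermediate proved otherwise.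

Step 1
Reactants: 1 (R)-3-bromo-2-methylpropan-1-ol
Product: 3 (R)-(5-bromo-4-methylpent-1-yn-1-yl)trimethylsilane, via bromo triflate 2 (not isolated)
Conditions: Tf2O, 2,6-lutidine, CH2Cl2, −78 °C; short silica plug; then LiC≡CSiMe3, THF–DMPU, −78 to −20 °C
Reagents that add atoms: lithium (trimethylsilyl)acetylide, [Li]C#C[Si](C)(C)C
Why: SN2 alkylation of an acetylide by a primary triflate, which reacts far faster than the β-branched primary bromide, forms C9–C10 and keeps the bromide that later becomes C7; the C8 stereocentre is not touched.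

Step 2
Reactants: 3 (R)-(5-bromo-4-methylpent-1-yn-1-yl)trimethylsilane
Product: 4 (R)-5-bromo-4-methylpent-1-yne
Conditions: K2CO3 (cat.), MeOH, rt
Reagents that add atoms: none
Why: Base-catalysed protodesilylation of an alkynylsilane frees the terminal alkyne needed for carbometalation without displacing the bromide.

Step 3
Reactants: 5 phenylacetaldehyde
Product: 6 (3,3-dibromoprop-2-en-1-yl)benzene
Conditions: CBr4, PPh3, CH2Cl2, 0 °C
Reagents that add atoms: carbon tetrabromide, BrC(Br)(Br)Br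
Why: Corey–Fuchs dibromo-olefination (Wittig-type reaction of the dibromomethylene ylide) converts the aldehyde into the 1,1-dibromoalkene that will carry C12–C14.

Step 4
Reactants: 4 (R)-5-bromo-4-methylpent-1-yne; 6 (3,3-dibromoprop-2-en-1-yl)benzene
Product: 9 [(2Z,4E,7R)-3,8-dibromo-5,7-dimethylocta-2,4-dien-1-yl]benzene, via alkenylalane 7 (not isolated), via alkenylzinc bromide 8 (not isolated)
Conditions: Me3Al, Cp2ZrCl2 (cat.), CH2Cl2, 0 °C to rt; then ZnBr2, 6, PdCl2(DPEphos) (cat.), THF, 0 °C to rt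
Reagents that add atoms: trimethylaluminium, C[Al](C)C
Why: Zirconium-catalysed syn-carboalumination puts methyl and aluminium cis on the alkyne (10E geometry), and the Negishi coupling of the derived alkenylzinc with the 1,1-dibromoalkene is trans-selective, replacing only the bromide trans to the benzylic CH2 so that C11 ends up trans to C14.

Step 5
Reactants: 9 [(2Z,4E,7R)-3,8-dibromo-5,7-dimethylocta-2,4-dien-1-yl]benzene
Product: 10 [(2E,4E,7R)-8-bromo-3,5,7-trimethylocta-2,4-dien-1-yl]benzene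
Conditions: Me2Zn, Pd(P(t-Bu)3)2 (cat.), THF, 0 °C to rt
Reagents that add atoms: dimethylzinc, C[Zn]C
Why: Negishi methylation of the remaining alkenyl bromide with a bulky trialkylphosphine catalyst, chosen because such catalysts couple 2-bromo-1,3-dienes with retention, fixes the 12E geometry, while the primary alkyl bromide does not undergo oxidative addition.

Step 6
Reactants: 10 [(2E,4E,7R)-8-bromo-3,5,7-trimethylocta-2,4-dien-1-yl]benzene
Product: 14 [(2E,4E,7R,9Z)-10-iodo-3,5,7,9-tetramethyldeca-2,4,9-trien-1-yl]benzene, via Grignard reagent 11 (not isolated), via alkylcopper 12 (not isolated), via alkenylcopper 13 (not isolated)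
Conditions: Mg, Et2O, reflux; CuBr·SMe2, Et2O–Me2S, −45 °C; propyne, −25 °C; then I2, −50 to 0 °C
Reagents that add atoms: propyne, CC#C; iodine, II
Why: Normant syn-carbocupration of propyne adds the alkyl group to the internal carbon and copper to the terminal carbon on the same side, and iodinolysis with retention gives the Z-iodide in which iodine is cis to C7, the geometry that later encodes C6.

Step 7
Reactants: 14 [(2E,4E,7R,9Z)-10-iodo-3,5,7,9-tetramethyldeca-2,4,9-trien-1-yl]benzene; 15 methyl (E)-4-oxopent-2-enoate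
Product: 18 methyl (2E,4R,5Z,8R,10E,12E)-4-hydroxy-4,6,8,10,12-pentamethyl-14-phenyltetradeca-2,5,10,12-tetraenoate, via alkenyllithium 16 (not isolated), via alkenyl(methyl)zinc 17 (not isolated)
Conditions: t-BuLi (2 equiv), Et2O, −78 °C; MeZnCl, −78 to 0 °C; TEEDA; then 15, Ti(OiPr)4, bis(hydroxycamphorsulfonamide) ligand of trans-cyclohexane-1,2-diamine (cat.), toluene, rt
Reagents that add atoms: none
Why: Iodine–lithium exchange with retention, transmetalation to the mixed alkenyl(methyl)zinc and titanium-catalysed, ligand-controlled 1,2-addition to the methyl ketone (catalytic asymmetric alkenylzinc addition to ketones) form C4–C5 and set C4 by delivery to the Si face (4R in 18, the 4S centre of the target), with C4 cis to C7 on the alkene.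

Step 8
Reactants: 18 methyl (2E,4R,5Z,8R,10E,12E)-4-hydroxy-4,6,8,10,12-pentamethyl-14-phenyltetradeca-2,5,10,12-tetraenoate
Product: 19 (2E,4R,5Z,8R,10E,12E)-4,6,8,10,12-pentamethyl-14-phenyltetradeca-2,5,10,12-tetraene-1,4-diol
Conditions: i-Bu2AlH, CH2Cl2, −78 to 0 °C; aq. potassium sodium tartrate
Reagents that add atoms: none
Why: 1,2-Reduction of the conjugated ester by the aluminium hydride gives the primary allylic alcohol and leaves the tertiary alcohol, the alkenes and both stereocentres untouched.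

Step 9
Reactants: 19 (2E,4R,5Z,8R,10E,12E)-4,6,8,10,12-pentamethyl-14-phenyltetradeca-2,5,10,12-tetraene-1,4-diol
Product: 20 (2E,4R,5Z,8R,10E,12E)-4-hydroxy-4,6,8,10,12-pentamethyl-14-phenyltetradeca-2,5,10,12-tetraenal
Conditions: MnO2, CH2Cl2, rt
Reagents that add atoms: none
Why: Chemoselective MnO2 oxidation of a primary allylic alcohol gives the E-enal under neutral conditions that do not ionise the tertiary bis-allylic alcohol.

Step 10
Reactants: 21 2,3-dimethylbut-2-ene
Product: 23 2-methoxypropan-2-yl hydroperoxide, via carbonyl oxide 22 (not isolated)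
Conditions: O3, MeOH–CH2Cl2, −78 °C
Reagents that add atoms: ozone, [O-][O+]=O; methanol, CO
Why: Ozonolysis in methanol (Criegee mechanism) splits the symmetrical alkene into acetone and its carbonyl oxide, which methanol traps as the α-methoxy hydroperoxide, a hydroperoxide whose ketal-type group can later be removed with mild acid.

Step 11
Reactants: 20 (2E,4R,5Z,8R,10E,12E)-4-hydroxy-4,6,8,10,12-pentamethyl-14-phenyltetradeca-2,5,10,12-tetraenal; 23 2-methoxypropan-2-yl hydroperoxide
Product: 25 (4S,5S)-4-[(2-methoxypropan-2-yl)peroxy]-5-methyl-5-[(1Z,4R,6E,8E)-2,4,6,8-tetramethyl-10-phenyldeca-1,6,8-trien-1-yl]oxolan-2-ol (both C2 anomers), via peroxy aldehyde 24 (not isolated)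
Conditions: (S)-α,α-bis[3,5-bis(trifluoromethyl)phenyl]prolinol trimethylsilyl ether (cat.), PhCO2H (cat.), toluene, 0 °C
Reagents that add atoms: none
Why: Iminium-ion catalysis (asymmetric organocatalytic oxa-Michael addition of a hydroperoxide to an enal) delivers the peroxide to C3 from the face of the E-iminium ion not shielded by the diarylsiloxymethyl group, which corresponds to 3S, and the C4 hydroxyl then closes the aldehyde to the five-membered lactol so that the addition cannot revert and no by-product is formed.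

Step 12
Reactants: 25 (4S,5S)-4-[(2-methoxypropan-2-yl)peroxy]-5-methyl-5-[(1Z,4R,6E,8E)-2,4,6,8-tetramethyl-10-phenyldeca-1,6,8-trien-1-yl]oxolan-2-ol
Product: 26 (4S,5S)-4-[(2-methoxypropan-2-yl)peroxy]-5-methyl-5-[(1Z,4R,6E,8E)-2,4,6,8-tetramethyl-10-phenyldeca-1,6,8-trien-1-yl]oxolan-2-one
Conditions: TEMPO (cat.), PhI(OAc)2, CH2Cl2, rt
Reagents that add atoms: none
Why: Oxoammonium (TEMPO/PhI(OAc)2) oxidation of a lactol to the lactone forms ring B under conditions mild enough for the peroxyketal, the allylic C4–O bond and the alkenes.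

Step 13
Reactants: 26 (4S,5S)-4-[(2-methoxypropan-2-yl)peroxy]-5-methyl-5-[(1Z,4R,6E,8E)-2,4,6,8-tetramethyl-10-phenyldeca-1,6,8-trien-1-yl]oxolan-2-one
Product: 27 (4S,5S)-4-hydroperoxy-5-methyl-5-[(1Z,4R,6E,8E)-2,4,6,8-tetramethyl-10-phenyldeca-1,6,8-trien-1-yl]oxolan-2-one
Conditions: PPTS (cat.), MeOH, 0 °C
Reagents that add atoms: none
Why: Acid-catalysed transketalisation of the mixed peroxyketal with methanol releases the free hydroperoxide and 2,2-dimethoxypropane under conditions too mild to ionise the tertiary allylic lactone.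

Step 14
Reactants: 27 (4S,5S)-4-hydroperoxy-5-methyl-5-[(1Z,4R,6E,8E)-2,4,6,8-tetramethyl-10-phenyldeca-1,6,8-trien-1-yl]oxolan-2-one
Product: 29 (3S,4S,6R,8R,10E,12E)-3,6-epidioxy-4,6,8,10,12-pentamethyl-14-phenyltetradeca-10,12-dien-4-olide (CNP0272658.1), via organomercurial 28 (not isolated)
Conditions: Hg(OAc)2, CH2Cl2, 0 °C; then Bu3SnH, THF, −20 to 0 °C
Reagents that add atoms: none
Why: Hg(OAc)2 forms a mercurinium ion on C5=C6 and the terminal oxygen of the C3 hydroperoxide opens it at C6 in an anti addition, after which Bu3SnH exchanges the C5–Hg bond for C–H through the alkylmercury hydride radical chain. The closest known reaction type is the cycloperoxymercuration–demercuration of unsaturated hydroperoxides to 1,2-dioxanes. Ring A closes in the 6-endo mode at the Markovnikov carbon, the 5-exo alternative at C5 being disfavoured because C5 is secondary, neopentyl-like and next to the electron-withdrawing C4–O bond. C6 is the only new stereocentre kept in the product: in an anti 6-endo addition the alkene substituent cis to C4 (C7, by the Z geometry) becomes axial and the methyl equatorial, and the cis-fused chair with the C4 methyl equatorial and the lactone oxygen axial places that axial C7 on the face of the lactone oxygen (6R), whereas the inverted chair would suffer a 1,3-diaxial clash of C7 with the C4 methyl. The step needs site selectivity for C5=C6 over the C10–C13 diene and must not cleave the O–O bond; the first is secured because only the C5=C6 mercurinium ion has a tethered nucleophile while complexation elsewhere is reversible, the second because the ring C5 radical cannot align with the O–O bond for epoxide formation and is quenched quickly by the tin hydride. The transient C5 stereocentre (mercury equatorial, anti to the new C6–O bond) is erased on reduction.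

**Compound list**
1 | (R)-3-bromo-2-methylpropan-1-ol | OC[C@@H](C)CBr | starting material
2 | (R)-3-bromo-2-methylpropyl trifluoromethanesulfonate | O=S(=O)(OC[C@@H](C)CBr)C(F)(F)F | intermediate
3 | (R)-(5-bromo-4-methylpent-1-yn-1-yl)trimethylsilane | C[Si](C)(C)C#CC[C@@H](C)CBr | intermediate
4 | (R)-5-bromo-4-methylpent-1-yne | C#CC[C@@H](C)CBr | intermediate
5 | phenylacetaldehyde | O=CCc1ccccc1 | starting material
6 | (3,3-dibromoprop-2-en-1-yl)benzene | BrC(Br)=CCc1ccccc1 | intermediate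
7 | [(1E,4R)-5-bromo-2,4-dimethylpent-1-en-1-yl]dimethylalumane | C[Al](C)/C=C(\C)C[C@@H](C)CBr | intermediate
8 | bromo[(1E,4R)-5-bromo-2,4-dimethylpent-1-en-1-yl]zinc | Br[Zn]/C=C(\C)C[C@@H](C)CBr | intermediate
9 | [(2Z,4E,7R)-3,8-dibromo-5,7-dimethylocta-2,4-dien-1-yl]benzene | BrC(=C\Cc1ccccc1)/C=C(\C)C[C@@H](C)CBr | intermediate
10 | [(2E,4E,7R)-8-bromo-3,5,7-trimethylocta-2,4-dien-1-yl]benzene | CC(=C\Cc1ccccc1)/C=C(\C)C[C@@H](C)CBr | intermediate
11 | bromo[(2R,4E,6E)-2,4,6-trimethyl-8-phenylocta-4,6-dien-1-yl]magnesium | CC(=C\Cc1ccccc1)/C=C(\C)C[C@@H](C)C[Mg]Br | intermediate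
12 | [(2R,4E,6E)-2,4,6-trimethyl-8-phenylocta-4,6-dien-1-yl]copper | CC(=C\Cc1ccccc1)/C=C(\C)C[C@@H](C)C[Cu] | intermediate
13 | [(1Z,4R,6E,8E)-2,4,6,8-tetramethyl-10-phenyldeca-1,6,8-trien-1-yl]copper | CC(=C\Cc1ccccc1)/C=C(\C)C[C@@H](C)C/C(C)=C\[Cu] | intermediate
14 | [(2E,4E,7R,9Z)-10-iodo-3,5,7,9-tetramethyldeca-2,4,9-trien-1-yl]benzene | CC(=C\Cc1ccccc1)/C=C(\C)C[C@@H](C)C/C(C)=C\I | intermediate
15 | methyl (E)-4-oxopent-2-enoate | CC(=O)/C=C/C(=O)OC | starting material
16 | [(1Z,4S,6E,8E)-2,4,6,8-tetramethyl-10-phenyldeca-1,6,8-trien-1-yl]lithium | CC(=C\Cc1ccccc1)/C=C(\C)C[C@@H](C)C/C(C)=C\[Li] | intermediate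
17 | methyl[(1Z,4R,6E,8E)-2,4,6,8-tetramethyl-10-phenyldeca-1,6,8-trien-1-yl]zinc | CC(=C\Cc1ccccc1)/C=C(\C)C[C@@H](C)C/C(C)=C\[Zn]C | intermediate
18 | methyl (2E,4R,5Z,8R,10E,12E)-4-hydroxy-4,6,8,10,12-pentamethyl-14-phenyltetradeca-2,5,10,12-tetraenoate | CC(=C\Cc1ccccc1)/C=C(\C)C[C@@H](C)C/C(C)=C\[C@](C)(O)/C=C/C(=O)OC | intermediate
19 | (2E,4R,5Z,8R,10E,12E)-4,6,8,10,12-pentamethyl-14-phenyltetradeca-2,5,10,12-tetraene-1,4-diol | CC(=C\Cc1ccccc1)/C=C(\C)C[C@@H](C)C/C(C)=C\[C@](C)(O)/C=C/CO | intermediate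
20 | (2E,4R,5Z,8R,10E,12E)-4-hydroxy-4,6,8,10,12-pentamethyl-14-phenyltetradeca-2,5,10,12-tetraenal | CC(=C\Cc1ccccc1)/C=C(\C)C[C@@H](C)C/C(C)=C\[C@](C)(O)/C=C/C=O | intermediate
21 | 2,3-dimethylbut-2-ene | CC(C)=C(C)C | starting material
22 | propan-2-one O-oxide (carbonyl oxide) | CC(C)=[O+][O-] | intermediate
23 | 2-methoxypropan-2-yl hydroperoxide | COC(C)(C)OO | intermediate
24 | (3S,4S,5Z,8R,10E,12E)-4-hydroxy-3-[(2-methoxypropan-2-yl)peroxy]-4,6,8,10,12-pentamethyl-14-phenyltetradeca-5,10,12-trienal | CC(=C\Cc1ccccc1)/C=C(\C)C[C@@H](C)C/C(C)=C\[C@](C)(O)[C@@H](OOC(C)(C)OC)CC=O | intermediate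
25 | (4S,5S)-4-[(2-methoxypropan-2-yl)peroxy]-5-methyl-5-[(1Z,4R,6E,8E)-2,4,6,8-tetramethyl-10-phenyldeca-1,6,8-trien-1-yl]oxolan-2-ol (both C2 anomers) | CC(=C\Cc1ccccc1)/C=C(\C)C[C@@H](C)C/C(C)=C\[C@]1(C)OC(O)C[C@@H]1OOC(C)(C)OC | intermediate
26 | (4S,5S)-4-[(2-methoxypropan-2-yl)peroxy]-5-methyl-5-[(1Z,4R,6E,8E)-2,4,6,8-tetramethyl-10-phenyldeca-1,6,8-trien-1-yl]oxolan-2-one | CC(=C\Cc1ccccc1)/C=C(\C)C[C@@H](C)C/C(C)=C\[C@]1(C)OC(=O)C[C@@H]1OOC(C)(C)OC | intermediate
27 | (4S,5S)-4-hydroperoxy-5-methyl-5-[(1Z,4R,6E,8E)-2,4,6,8-tetramethyl-10-phenyldeca-1,6,8-trien-1-yl]oxolan-2-one | CC(=C\Cc1ccccc1)/C=C(\C)C[C@@H](C)C/C(C)=C\[C@]1(C)OC(=O)C[C@@H]1OO | intermediate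
28 | (3S,4R,5R,6R,8R,10E,12E)-5-(acetoxymercurio)-3,6-epidioxy-4,6,8,10,12-pentamethyl-14-phenyltetradeca-10,12-dien-4-olide | CC(=C\Cc1ccccc1)/C=C(\C)C[C@@H](C)C[C@]1(C)[C@H]([Hg]OC(C)=O)[C@]2(C)OC(=O)C[C@@H]2OO1 | intermediate
29 | (3S,4S,6R,8R,10E,12E)-3,6-epidioxy-4,6,8,10,12-pentamethyl-14-phenyltetradeca-10,12-dien-4-olide (CNP0272658.1; cis-fused 1,2-dioxane/γ-lactone) | CC(=C\Cc1ccccc1)/C=C(\C)C[C@@H](C)C[C@]1(C)C[C@]2(C)OC(=O)C[C@@H]2OO1 | target

**Step count:** 14 steps in total; longest linear sequence 12 steps (steps 1, 2, 4–9 and 11–14, from 1).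

**Steps most likely to fail, with fallbacks**

Step 11. The conjugate addition may be slow because C3 is flanked by the fully substituted C4; the intermediate enamine may collapse onto the O–O bond (epoxide formation); and catalyst control may be eroded. The fallback sets out from 14 and rejoins at 29. It anchors the peroxide on an aldehyde carbon, where steric demand does not matter, and sets C3 only at the end by a reversible oxa-Michael closure.
- Reagent 17 (made from 14 as in step 7) is added under the same titanium catalysis to 1,1-dimethoxypropan-2-one to give (2S,3Z,6R,8E,10E)-1,1-dimethoxy-2,4,6,8,10-pentamethyl-12-phenyldodeca-3,8,10-trien-2-ol F5.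
- LiBF4 in wet MeCN frees the aldehyde (2S,3Z,6R,8E,10E)-2-hydroxy-2,4,6,8,10-pentamethyl-12-phenyldodeca-3,8,10-trienal F6.
- Aqueous H2O2 converts the aldehyde into its perhydrate, whose OOH group is cyclised with Hg(OAc)2 and reduced with Bu3SnH as in step 14 to the peroxy-lactol (4S,6R)-4,6-dimethyl-6-[(2R,4E,6E)-2,4,6-trimethyl-8-phenylocta-4,6-dien-1-yl]-1,2-dioxane-3,4-diol F7.
- Horner–Wadsworth–Emmons olefination (trimethyl phosphonoacetate, LiCl, i-Pr2NEt) opens the lactol to methyl (2E,4S,6R,8R,10E,12E)-6-hydroperoxy-4-hydroxy-4,6,8,10,12-pentamethyl-14-phenyltetradeca-2,10,12-trienoate F8.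
- F8 should reclose by oxa-Michael addition (Et3N, CF3CH2OH) with the CH2CO2Me group equatorial to methyl 2-[(3S,4S,6R)-4-hydroxy-4,6-dimethyl-6-[(2R,4E,6E)-2,4,6-trimethyl-8-phenylocta-4,6-dien-1-yl]-1,2-dioxan-3-yl]acetate F9.
- PPTS in warm benzene lactonises F9 to 29.

Step 14. The closure may go 5-exo to a 1,2-dioxolane, the mercury salt may be consumed at the side-chain diene, or the two chair transition states may not be well differentiated. The fallback sets out from 27 and rejoins at 29. It closes the same O–C6 bond by allylic substitution instead of alkene activation and re-forms the lactone afterwards.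
- BF3·OEt2 (CH2Cl2, −78 to −40 °C) ionises the tertiary allylic C4–O bond of the lactone, and the hydroperoxide captures the allyl cation at C6 to give 2-[(3S,6R)-4,6-dimethyl-6-[(2R,4E,6E)-2,4,6-trimethyl-8-phenylocta-4,6-dien-1-yl]-3,6-dihydro-1,2-dioxin-3-yl]acetic acid F10. C6 is not controlled here, so its epimer would have to be separated.
- Iodolactonisation (I2, NaHCO3, MeCN) rebuilds the cis-fused lactone by anti addition across C4=C5, giving (3S,4R,5S,6R,8R,10E,12E)-5-iodo-3,6-epidioxy-4,6,8,10,12-pentamethyl-14-phenyltetradeca-10,12-dien-4-olide F11.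
- Bu3SnH with AIBN removes the iodine to give 29.

Step 7. The ligand may discriminate the ketone faces poorly with this hindered Z-alkenylzinc, and lithium salts may promote an unselective background addition. The fallback sets out from 14 and rejoins at 20. It sets C4 by reagent-controlled epoxidation instead.
- Stille coupling of 14 with (E)-3-(tributylstannyl)but-2-en-1-ol (Pd2(dba)3, AsPh3, NMP) gives (2E,4Z,7R,9E,11E)-3,5,7,9,11-pentamethyl-13-phenyltrideca-2,4,9,11-tetraen-1-ol F1.
- Sharpless asymmetric epoxidation (Ti(OiPr)4, L-(+)-diethyl tartrate, t-BuOOH, −20 °C) of the allylic alkene gives [(2S,3S)-3-methyl-3-[(1Z,4R,6E,8E)-2,4,6,8-tetramethyl-10-phenyldeca-1,6,8-trien-1-yl]oxiran-2-yl]methanol F2.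
- Appel iodination (I2, PPh3, imidazole) gives (2R,3S)-2-(iodomethyl)-3-methyl-3-[(1Z,4R,6E,8E)-2,4,6,8-tetramethyl-10-phenyldeca-1,6,8-trien-1-yl]oxirane F3.
- Zn in EtOH opens the epoxy iodide reductively to the tertiary allylic alcohol (3R,4Z,7R,9E,11E)-3,5,7,9,11-pentamethyl-13-phenyltrideca-1,4,9,11-tetraen-3-ol F4, keeping the C4–O bond.
- Cross-metathesis of the vinyl group with crotonaldehyde (second-generation Hoveyda–Grubbs catalyst, CH2Cl2, 40 °C) gives 20.

**Further compounds**
F1 | step 7 | (2E,4Z,7R,9E,11E)-3,5,7,9,11-pentamethyl-13-phenyltrideca-2,4,9,11-tetraen-1-ol | CC(=C\Cc1ccccc1)/C=C(\C)C[C@@H](C)C/C(C)=C\C(C)=C\CO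
F2 | step 7 | [(2S,3S)-3-methyl-3-[(1Z,4R,6E,8E)-2,4,6,8-tetramethyl-10-phenyldeca-1,6,8-trien-1-yl]oxiran-2-yl]methanol | CC(=C\Cc1ccccc1)/C=C(\C)C[C@@H](C)C/C(C)=C\[C@]1(C)O[C@H]1CO
F3 | step 7 | (2R,3S)-2-(iodomethyl)-3-methyl-3-[(1Z,4R,6E,8E)-2,4,6,8-tetramethyl-10-phenyldeca-1,6,8-trien-1-yl]oxirane | CC(=C\Cc1ccccc1)/C=C(\C)C[C@@H](C)C/C(C)=C\[C@]1(C)O[C@H]1CI
F4 | step 7 | (3R,4Z,7R,9E,11E)-3,5,7,9,11-pentamethyl-13-phenyltrideca-1,4,9,11-tetraen-3-ol | CC(=C\Cc1ccccc1)/C=C(\C)C[C@@H](C)C/C(C)=C\[C@](C)(O)C=C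
F5 | step 11 | (2S,3Z,6R,8E,10E)-1,1-dimethoxy-2,4,6,8,10-pentamethyl-12-phenyldodeca-3,8,10-trien-2-ol | CC(=C\Cc1ccccc1)/C=C(\C)C[C@@H](C)C/C(C)=C\[C@](C)(O)C(OC)OC
F6 | step 11 | (2S,3Z,6R,8E,10E)-2-hydroxy-2,4,6,8,10-pentamethyl-12-phenyldodeca-3,8,10-trienal | CC(=C\Cc1ccccc1)/C=C(\C)C[C@@H](C)C/C(C)=C\[C@](C)(O)C=O
F7 | step 11 | (4S,6R)-4,6-dimethyl-6-[(2R,4E,6E)-2,4,6-trimethyl-8-phenylocta-4,6-dien-1-yl]-1,2-dioxane-3,4-diol (both C3 anomers) | CC(=C\Cc1ccccc1)/C=C(\C)C[C@@H](C)C[C@]1(C)C[C@](C)(O)C(O)OO1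
F8 | step 11 | methyl (2E,4S,6R,8R,10E,12E)-6-hydroperoxy-4-hydroxy-4,6,8,10,12-pentamethyl-14-phenyltetradeca-2,10,12-trienoate | CC(=C\Cc1ccccc1)/C=C(\C)C[C@@H](C)C[C@@](C)(OO)C[C@](C)(O)/C=C/C(=O)OC
F9 | step 11 | methyl 2-[(3S,4S,6R)-4-hydroxy-4,6-dimethyl-6-[(2R,4E,6E)-2,4,6-trimethyl-8-phenylocta-4,6-dien-1-yl]-1,2-dioxan-3-yl]acetate | CC(=C\Cc1ccccc1)/C=C(\C)C[C@@H](C)C[C@]1(C)C[C@](C)(O)[C@H](CC(=O)OC)OO1
F10 | step 14 | 2-[(3S,6R)-4,6-dimethyl-6-[(2R,4E,6E)-2,4,6-trimethyl-8-phenylocta-4,6-dien-1-yl]-3,6-dihydro-1,2-dioxin-3-yl]acetic acid | CC(=C\Cc1ccccc1)/C=C(\C)C[C@@H](C)C[C@]1(C)C=C(C)[C@H](CC(=O)O)OO1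
F11 | step 14 | (3S,4R,5S,6R,8R,10E,12E)-5-iodo-3,6-epidioxy-4,6,8,10,12-pentamethyl-14-phenyltetradeca-10,12-dien-4-olide | CC(=C\Cc1ccccc1)/C=C(\C)C[C@@H](C)C[C@]1(C)[C@@H](I)[C@]2(C)OC(=O)C[C@@H]2OO1
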